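**Plan**
Rings are lettered A to E from the phloroglucinol end. Ether oxygens join ring A to carbon 1 of ring B, carbon 5 of ring B to carbon 1 of ring C, carbon 2 of ring C to carbon 1 of ring D, and carbon 4 of ring D to carbon 1 of ring E.
Retrosynthesis: the O-protecting groups go first (ten methyl, two ethyl, one benzyl), then the two ether bonds at carbons 1 and 2 of ring C, with ring C as 1-bromo-2-iodo-3,4,5-trimethoxybenzene. Rings A–B and rings D–E are the same diaryl ether skeleton, so both halves go back to one phenol; its trioxygenated ring is cut across the 5–6 and 1–2 bonds to an aryl ethynyl ether and a cyclobutenone.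
Feature used: the oxygen on carbon 4 of ring D lies between two oxygenated carbons and carries ring E, a 1,3,4,5-tetraoxygenated benzene with carbons 2 and 6 unsubstituted. Ring A with ring B repeats this pattern, so one benzannulation product serves both halves and no crowded oxygen is ever arylated.
Forward: ring D phenol → ynol ether → benzannulation to the diaryl ether phenol. One portion is O-methylated and debenzylated (free hydroxyl on ring D) and joined at the iodide carbon of ring C; a second portion is used as it is (free hydroxyl on ring B) and joined at the bromide carbon. Hydrogenolysis and BBr3 then free all hydroxyls.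
Stereochemistry: the target has no stereocentre and no stable axis, so nothing has to be set.

Key step: step 6

Remark: the target is taken as the free tridecahydroxy compound, worked up and isolated under argon because polyphenols of this kind oxidise in air.

**Step 1**
Reactants: 1 2,6-dimethoxy-1,4-benzoquinone
Product: 2 2,6-dimethoxybenzene-1,4-diol
Conditions: Na2S2O4, EtOAc/H2O, rt, argon
Reagents that add atoms: none
Why: Dithionite reduction of a p-benzoquinone to its hydroquinone is fast and clean in a two-phase system and leaves the methoxy groups untouched.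

**Step 2**
Reactants: 2 2,6-dimethoxybenzene-1,4-diol
Product: 3 4-(benzyloxy)-2,6-dimethoxyphenol
Conditions: BnBr (1.0 equiv), K2CO3 (1.1 equiv), acetone, rt, argon
Reagents that add atoms: benzyl bromide, BrCc1ccccc1
Why: Williamson etherification with limiting benzyl bromide should go to the hydroxyl on carbon 4, which is the more acidic (two meta methoxy groups) and the unhindered one, whereas the hydroxyl on carbon 1 is flanked by two methoxy groups.

**Step 3**
Reactants: 3 4-(benzyloxy)-2,6-dimethoxyphenol; 4 trichloroethylene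
Product: 6 5-(benzyloxy)-2-{[(E)-1,2-dichloroethenyl]oxy}-1,3-dimethoxybenzene, via dichloroacetylene 5 (not isolated)
Conditions: K2CO3, DMF, 70 °C
Reagents that add atoms: none
Why: Base converts trichloroethylene into dichloroacetylene 5 by loss of HCl, and anti addition of the phenoxide followed by protonation gives the (E)-1,2-dichlorovinyl ether, the standard first stage of ynol ether synthesis, which tolerates a 2,6-disubstituted phenoxide because the electrophile is linear and small.

**Step 4**
Reactants: 6 5-(benzyloxy)-2-{[(E)-1,2-dichloroethenyl]oxy}-1,3-dimethoxybenzene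
Product: 9 5-(benzyloxy)-2-(ethynyloxy)-1,3-dimethoxybenzene, via chloroalkyne 7 (not isolated), via lithium acetylide 8 (not isolated)
Conditions: n-BuLi (2.3 equiv), THF, −78 → −40 °C; then H2O (pH 7 buffer), −78 → 0 °C
Reagents that add atoms: none
Why: n-BuLi effects elimination of HCl to chloroalkyne 7 and then chlorine–lithium exchange to acetylide 8, whose protonation gives the terminal ynol ether (the usual dichlorovinyl ether to ynol ether conversion); at −78 °C neither the benzyl ether nor the ring is metalated at a competitive rate.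

**Step 5**
Reactants: 10 methoxyacetyl chloride; 11 ethoxyacetylene
Product: 13 3-ethoxy-4-methoxycyclobut-2-en-1-one (racemic), via methoxyketene 12 (not isolated)
Conditions: Et3N, 11 (2 equiv), MeCN, slow addition of 10, 0 °C → rt
Reagents that add atoms: none
Why: Dehydrochlorination gives methoxyketene 12, which undergoes (2+2) ketene–alkyne cycloaddition with the terminal carbon of ethoxyacetylene attacking the ketene carbonyl carbon, the standard route to 3-ethoxycyclobutenones; the stereocentre at carbon 4 forms racemic and disappears in step 6.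

**Step 6**
Reactants: 9 5-(benzyloxy)-2-(ethynyloxy)-1,3-dimethoxybenzene; 13 3-ethoxy-4-methoxycyclobut-2-en-1-one
Product: 18 5-[4-(benzyloxy)-2,6-dimethoxyphenoxy]-3-ethoxy-2-methoxyphenol, via vinylketene 14 (not isolated), via vinylcyclobutenone 15 (not isolated), via dienylketene 16 (not isolated), via cyclohexadienone 17 (not isolated)
Conditions: 13 (2 equiv), toluene, 80 → 110 °C, sealed tube; then K2CO3, MeOH, rt
Reagents that add atoms: none
Why: On heating, 13 opens by conrotatory four-electron electrocyclic cleavage (the methoxy group on carbon 4 turning outward) to vinylketene 14, whose ketene C=C bond adds (2+2) to the electron-rich triple bond of 9 to give 2-vinylcyclobutenone 15; a second four-electron opening gives dienylketene 16, which closes the new ring by thermal disrotatory six-electron electrocyclisation and tautomerises from cyclohexadienone 17 to the phenol. This is the Danheiser benzannulation of a cyclobutenone with an alkynyl ether, here with an aryl in place of an alkyl or silyl ynol ether. The net result is insertion of the two alkyne carbons between the carbonyl carbon and carbon 2 of 13, which creates the bonds between carbons 5 and 6 and between carbons 1 and 2 of ring E, and the crowded oxygen on carbon 4 of ring D never attacks an aromatic carbon because it already sits on the alkyne. No stereocentre is created, and the stereocentres of 13, 15 and 17 vanish on aromatisation. The selectivity needed is regiochemical: the oxygen-polarised ynol ether puts its nucleophilic terminal carbon on the ketene carbonyl carbon, so the aryloxy group ends at carbon 1 of the new ring, meta to the new hydroxyl at carbon 5, with ethoxy at carbon 3 and methoxy at carbon 4. An aryl ynol ether has no β-hydrogen for retro-ene loss of ketene at this temperature, and the closing methanolysis returns any product that was O-acylated by the vinylketene.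

**Step 7**
Reactants: 18 5-[4-(benzyloxy)-2,6-dimethoxyphenoxy]-3-ethoxy-2-methoxyphenol
Product: 19 5-(benzyloxy)-2-(3-ethoxy-4,5-dimethoxyphenoxy)-1,3-dimethoxybenzene
Conditions: MeI, K2CO3, DMF, rt
Reagents that add atoms: iodomethane, CI
Why: Williamson methylation of the only free phenol caps the hydroxyl on carbon 5 of ring E in the portion destined for the D–E half, so that the later hydrogenolysis frees a single hydroxyl.

**Step 8**
Reactants: 19 5-(benzyloxy)-2-(3-ethoxy-4,5-dimethoxyphenoxy)-1,3-dimethoxybenzene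
Product: 20 4-(3-ethoxy-4,5-dimethoxyphenoxy)-3,5-dimethoxyphenol
Conditions: H2 (1 atm), Pd/C, EtOAc/MeOH, rt
Reagents that add atoms: none
Why: Hydrogenolysis of the single benzyl ether over Pd/C leaves aryl methyl, aryl ethyl and diaryl ethers intact and frees the unhindered hydroxyl on carbon 1 of ring D.

**Step 9**
Reactants: 21 5-bromo-1,2,3-trimethoxybenzene
Product: 22 1-bromo-2-iodo-3,4,5-trimethoxybenzene
Conditions: N-iodosuccinimide, CF3CO2H (cat.), MeCN, rt
Reagents that add atoms: N-iodosuccinimide, O=C1CCC(=O)N1I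
Why: Electrophilic aromatic iodination at the only type of free position, ortho and para to methoxy groups, puts iodine on the carbon that becomes carbon 2 of ring C, next to the bromine that marks carbon 1.

**Step 10**
Reactants: 20 4-(3-ethoxy-4,5-dimethoxyphenoxy)-3,5-dimethoxyphenol; 22 1-bromo-2-iodo-3,4,5-trimethoxybenzene
Product: 23 1-bromo-2-[4-(3-ethoxy-4,5-dimethoxyphenoxy)-3,5-dimethoxyphenoxy]-3,4,5-trimethoxybenzene
Conditions: CuI (10 mol%), picolinic acid (20 mol%), K3PO4, DMSO, 90 °C; 22 (2 equiv)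
Reagents that add atoms: none
Why: Ullmann diaryl ether coupling in which copper engages the carbon–iodine bond much faster than the carbon–bromine bond, as in the selective O-arylation of phenols with 1-bromo-2-iodoarenes; the picolinic acid system suits ortho-substituted halides, the phenol is unhindered, and excess 22 suppresses a second arylation.

**Step 11**
Reactants: 18 5-[4-(benzyloxy)-2,6-dimethoxyphenoxy]-3-ethoxy-2-methoxyphenol; 23 1-bromo-2-[4-(3-ethoxy-4,5-dimethoxyphenoxy)-3,5-dimethoxyphenoxy]-3,4,5-trimethoxybenzene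
Product: 24 1-{5-[4-(benzyloxy)-2,6-dimethoxyphenoxy]-3-ethoxy-2-methoxyphenoxy}-2-[4-(3-ethoxy-4,5-dimethoxyphenoxy)-3,5-dimethoxyphenoxy]-3,4,5-trimethoxybenzene
Conditions: CuI (20 mol%), N,N-dimethylglycine (40 mol%), Cs2CO3, 1,4-dioxane, 105 °C
Reagents that add atoms: none
Why: Ullmann diaryl ether coupling of the benzannulation phenol itself, whose free hydroxyl is the oxygen on carbon 5 of ring B, with an aryl bromide bearing one ortho aryloxy group; amino acid-ligated CuI with Cs2CO3 is well established for such electron-rich pairs, the benzyl ether on ring A is inert, and no other halogen or free hydroxyl is present.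

**Step 12**
Reactants: 24 1-{5-[4-(benzyloxy)-2,6-dimethoxyphenoxy]-3-ethoxy-2-methoxyphenoxy}-2-[4-(3-ethoxy-4,5-dimethoxyphenoxy)-3,5-dimethoxyphenoxy]-3,4,5-trimethoxybenzene
Product: 25 4-{3-ethoxy-5-[2-[4-(3-ethoxy-4,5-dimethoxyphenoxy)-3,5-dimethoxyphenoxy]-3,4,5-trimethoxyphenoxy]-4-methoxyphenoxy}-3,5-dimethoxyphenol
Conditions: H2 (1 atm), Pd/C, EtOAc/MeOH, rt
Reagents that add atoms: none
Why: Hydrogenolysis removes the single benzyl ether on ring A without touching alkyl or diaryl ethers, and doing it before the Lewis acid step keeps benzyl cations away from five electron-rich rings that could be C-benzylated.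

**Step 13**
Reactants: 25 the pentamer with one free hydroxyl on ring A, ten methyl ethers and two ethyl ethers
Product: 26 2-{3-[2-[3,5-dihydroxy-4-(3,4,5-trihydroxyphenoxy)phenoxy]-3,4,5-trihydroxyphenoxy]-4,5-dihydroxyphenoxy}benzene-1,3,5-triol (CNP0228612.0)
Conditions: BBr3 (30 equiv), CH2Cl2, −78 °C → rt; then H2O, 0 °C, argon
Reagents that add atoms: none
Why: Lewis acid dealkylation with BBr3 cleaves aryl methyl and ethyl ethers by bromide attack on the O-alkyl carbon of the boron complex and cannot cleave diaryl ether bonds, so hydrolysis of the aryl borates should give the tridecahydroxy target.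

**Compound list**
1 | 2,6-dimethoxy-1,4-benzoquinone | COC1=CC(=O)C=C(OC)C1=O | starting material
2 | 2,6-dimethoxybenzene-1,4-diol | COc1cc(O)cc(OC)c1O | intermediate
3 | 4-(benzyloxy)-2,6-dimethoxyphenol | COc1cc(OCc2ccccc2)cc(OC)c1O | intermediate
4 | trichloroethylene | ClC=C(Cl)Cl | starting material
5 | dichloroacetylene | ClC#CCl | intermediate
6 | 5-(benzyloxy)-2-{[(E)-1,2-dichloroethenyl]oxy}-1,3-dimethoxybenzene | Cl/C=C(Cl)\Oc1c(OC)cc(OCc2ccccc2)cc1OC | intermediate
7 | 5-(benzyloxy)-2-[(chloroethynyl)oxy]-1,3-dimethoxybenzene | ClC#COc1c(OC)cc(OCc2ccccc2)cc1OC | intermediate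
8 | lithium 2-[4-(benzyloxy)-2,6-dimethoxyphenoxy]ethynide | [Li]C#COc1c(OC)cc(OCc2ccccc2)cc1OC | intermediate
9 | 5-(benzyloxy)-2-(ethynyloxy)-1,3-dimethoxybenzene | C#COc1c(OC)cc(OCc2ccccc2)cc1OC | intermediate
10 | methoxyacetyl chloride | COCC(Cl)=O | starting material
11 | ethoxyacetylene | CCOC#C | starting material
12 | methoxyketene | COC=C=O | intermediate
13 | 3-ethoxy-4-methoxycyclobut-2-en-1-one (racemic) | CCOC1=CC(=O)C1OC | intermediate
14 | (3Z)-3-ethoxy-4-methoxybuta-1,3-dien-1-one | O=C=C/C(OCC)=C/OC | intermediate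
15 | 3-[4-(benzyloxy)-2,6-dimethoxyphenoxy]-4-[(Z)-1-ethoxy-2-methoxyethenyl]cyclobut-2-en-1-one (racemic) | O=C1C=C(Oc2c(OC)cc(OCc3ccccc3)cc2OC)C1/C(OCC)=C/OC | intermediate
16 | (3E,5Z)-3-[4-(benzyloxy)-2,6-dimethoxyphenoxy]-5-ethoxy-6-methoxyhexa-1,3,5-trien-1-one | O=C=C/C(Oc1c(OC)cc(OCc2ccccc2)cc1OC)=C\C(OCC)=C\OC | intermediate
17 | 3-[4-(benzyloxy)-2,6-dimethoxyphenoxy]-5-ethoxy-6-methoxycyclohexa-2,4-dien-1-one (racemic) | O=C1C=C(Oc2c(OC)cc(OCc3ccccc3)cc2OC)C=C(OCC)C1OC | intermediate
18 | 5-[4-(benzyloxy)-2,6-dimethoxyphenoxy]-3-ethoxy-2-methoxyphenol | Oc1cc(Oc2c(OC)cc(OCc3ccccc3)cc2OC)cc(OCC)c1OC | intermediate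
19 | 5-(benzyloxy)-2-(3-ethoxy-4,5-dimethoxyphenoxy)-1,3-dimethoxybenzene | COc1cc(Oc2c(OC)cc(OCc3ccccc3)cc2OC)cc(OCC)c1OC | intermediate
20 | 4-(3-ethoxy-4,5-dimethoxyphenoxy)-3,5-dimethoxyphenol | COc1cc(Oc2c(OC)cc(O)cc2OC)cc(OCC)c1OC | intermediate
21 | 5-bromo-1,2,3-trimethoxybenzene | COc1cc(Br)cc(OC)c1OC | starting material
22 | 1-bromo-2-iodo-3,4,5-trimethoxybenzene | COc1cc(Br)c(I)c(OC)c1OC | intermediate
23 | 1-bromo-2-[4-(3-ethoxy-4,5-dimethoxyphenoxy)-3,5-dimethoxyphenoxy]-3,4,5-trimethoxybenzene | COc1cc(Br)c(Oc2cc(OC)c(Oc3cc(OCC)c(OC)c(OC)c3)c(OC)c2)c(OC)c1OC | intermediate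
24 | 1-{5-[4-(benzyloxy)-2,6-dimethoxyphenoxy]-3-ethoxy-2-methoxyphenoxy}-2-[4-(3-ethoxy-4,5-dimethoxyphenoxy)-3,5-dimethoxyphenoxy]-3,4,5-trimethoxybenzene | C(c1ccccc1)Oc1cc(OC)c(Oc2cc(OCC)c(OC)c(Oc3cc(OC)c(OC)c(OC)c3Oc3cc(OC)c(Oc4cc(OCC)c(OC)c(OC)c4)c(OC)c3)c2)c(OC)c1 | intermediate
25 | 4-{3-ethoxy-5-[2-[4-(3-ethoxy-4,5-dimethoxyphenoxy)-3,5-dimethoxyphenoxy]-3,4,5-trimethoxyphenoxy]-4-methoxyphenoxy}-3,5-dimethoxyphenol | Oc1cc(OC)c(Oc2cc(OCC)c(OC)c(Oc3cc(OC)c(OC)c(OC)c3Oc3cc(OC)c(Oc4cc(OCC)c(OC)c(OC)c4)c(OC)c3)c2)c(OC)c1 | intermediate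
26 | 2-{3-[2-[3,5-dihydroxy-4-(3,4,5-trihydroxyphenoxy)phenoxy]-3,4,5-trihydroxyphenoxy]-4,5-dihydroxyphenoxy}benzene-1,3,5-triol (CNP0228612.0) | Oc1cc(O)c(Oc2cc(O)c(O)c(Oc3cc(O)c(O)c(O)c3Oc3cc(O)c(Oc4cc(O)c(O)c(O)c4)c(O)c3)c2)c(O)c1 | target

**Step count and risks**
Total: 13 steps. Longest linear sequence: 11 steps (1, 2, 3, 4, 6, 7, 8, 10, 11, 12, 13).

Step 6. The alkoxy-substituted vinylketene may dimerise or acylate phenols faster than it is captured by the less nucleophilic aryl ynol ether, or the terminal ynol ether may oligomerise on heating. The fallback makes the ether bond between ring D and ring E by copper-mediated arylation of the hindered phenol, and it also makes steps 3 to 5 unnecessary. It sets out from phenol 3 and returns at 18. Commercial 5-bromo-3-ethoxy-2-hydroxybenzaldehyde is O-methylated (MeI, K2CO3, DMF) to 5-bromo-3-ethoxy-2-methoxybenzaldehyde F1. Ullmann coupling of 3 with this unhindered bromide (CuI, N,N-dimethylglycine, Cs2CO3, dioxane, 105 °C) should give 5-[4-(benzyloxy)-2,6-dimethoxyphenoxy]-3-ethoxy-2-methoxybenzaldehyde F2. Baeyer–Villiger (Dakin-type) oxidation with mCPBA in CH2Cl2 gives 5-[4-(benzyloxy)-2,6-dimethoxyphenoxy]-3-ethoxy-2-methoxyphenyl formate F3, which is cleaved in the same flask (KOH, MeOH/H2O) to 18.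

Step 10. Oxidative addition at the doubly flanked carbon–iodine bond may be too slow, so that reaction at the open bromide, a second arylation or loss of iodine takes over. The fallback activates the flanked carbon with an ortho formyl group and carries no second halogen. It sets out from phenol 20 and returns at 24. Ullmann coupling of 20 with commercial 2-bromo-3,4,5-trimethoxybenzaldehyde (CuI, Cs2CO3, DMF, 110 °C) should give 2-[4-(3-ethoxy-4,5-dimethoxyphenoxy)-3,5-dimethoxyphenoxy]-3,4,5-trimethoxybenzaldehyde F4. mCPBA oxidation gives 2-[4-(3-ethoxy-4,5-dimethoxyphenoxy)-3,5-dimethoxyphenoxy]-3,4,5-trimethoxyphenyl formate F5, which is hydrolysed (KOH, MeOH/H2O) to 2-[4-(3-ethoxy-4,5-dimethoxyphenoxy)-3,5-dimethoxyphenoxy]-3,4,5-trimethoxyphenol F6. Tf2O and pyridine in CH2Cl2 at 0 °C convert this into 2-[4-(3-ethoxy-4,5-dimethoxyphenoxy)-3,5-dimethoxyphenoxy]-3,4,5-trimethoxyphenyl trifluoromethanesulfonate F7. This triflate takes the place of bromide 23 in a palladium-catalysed carbon–oxygen coupling with phenol 18 (Pd(OAc)2, t-BuXPhos, K3PO4, toluene, 100 °C) to give 24.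

Step 11. Oxidative addition of copper to the electron-rich bromide next to a bulky aryloxy group may be slow, so that reductive loss of bromine or decomposition of the phenol at 105 °C takes over. The fallback turns the halide into the nucleophilic partner and couples oxidatively at room temperature. It sets out from bromide 23 and returns at 24. Bromine–lithium exchange (n-BuLi, THF, −78 °C), trapping with B(OiPr)3 and mild acid work-up should give {2-[4-(3-ethoxy-4,5-dimethoxyphenoxy)-3,5-dimethoxyphenoxy]-3,4,5-trimethoxyphenyl}boronic acid F8. Chan–Lam coupling of this boronic acid with phenol 18 (Cu(OAc)2, pyridine, 4 Å molecular sieves, CH2Cl2, air, rt) gives 24.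

**Further compounds**
F1 | step 6 | 5-bromo-3-ethoxy-2-methoxybenzaldehyde | CCOc1cc(Br)cc(C=O)c1OC
F2 | step 6 | 5-[4-(benzyloxy)-2,6-dimethoxyphenoxy]-3-ethoxy-2-methoxybenzaldehyde | CCOc1cc(Oc2c(OC)cc(OCc3ccccc3)cc2OC)cc(C=O)c1OC
F3 | step 6 | 5-[4-(benzyloxy)-2,6-dimethoxyphenoxy]-3-ethoxy-2-methoxyphenyl formate | O=COc1cc(Oc2c(OC)cc(OCc3ccccc3)cc2OC)cc(OCC)c1OC
F4 | step 10 | 2-[4-(3-ethoxy-4,5-dimethoxyphenoxy)-3,5-dimethoxyphenoxy]-3,4,5-trimethoxybenzaldehyde | COc1cc(C=O)c(Oc2cc(OC)c(Oc3cc(OCC)c(OC)c(OC)c3)c(OC)c2)c(OC)c1OC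
F5 | step 10 | 2-[4-(3-ethoxy-4,5-dimethoxyphenoxy)-3,5-dimethoxyphenoxy]-3,4,5-trimethoxyphenyl formate | COc1cc(OC=O)c(Oc2cc(OC)c(Oc3cc(OCC)c(OC)c(OC)c3)c(OC)c2)c(OC)c1OC
F6 | step 10 | 2-[4-(3-ethoxy-4,5-dimethoxyphenoxy)-3,5-dimethoxyphenoxy]-3,4,5-trimethoxyphenol | COc1cc(O)c(Oc2cc(OC)c(Oc3cc(OCC)c(OC)c(OC)c3)c(OC)c2)c(OC)c1OC
F7 | step 10 | 2-[4-(3-ethoxy-4,5-dimethoxyphenoxy)-3,5-dimethoxyphenoxy]-3,4,5-trimethoxyphenyl trifluoromethanesulfonate | COc1cc(OS(=O)(=O)C(F)(F)F)c(Oc2cc(OC)c(Oc3cc(OCC)c(OC)c(OC)c3)c(OC)c2)c(OC)c1OC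
F8 | step 11 | {2-[4-(3-ethoxy-4,5-dimethoxyphenoxy)-3,5-dimethoxyphenoxy]-3,4,5-trimethoxyphenyl}boronic acid | COc1cc(B(O)O)c(Oc2cc(OC)c(Oc3cc(OCC)c(OC)c(OC)c3)c(OC)c2)c(OC)c1OC
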